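**Plan**

1. Retrosynthetic cuts, in order: the acetate and the C2 carbonyl (functional-group changes); C12–C13 of the macrocycle (reductive diene–ketone coupling); C1–C2 (Nozaki–Hiyama–Kishi); O–C9 of the oxolane (alkynol cycloisomerisation); the epoxide oxygen (Sharpless); C2–C3 and C4–CH3 (carboalumination); C4–C5 and C10–C11 (acetylide/epoxide openings); C9≡C10 (lactol homologation).
2. Enabling feature: the bishomoallylic tertiary carbinol array C12(O)–C13H2–C14H2–C1=C15Me2 in the 14-membered carbocycle (13-membered ring through the oxolane oxygen) is the retron of a 1,3-diene/ketone homoallylation, so the open precursor needs only a methyl ketone and a vinyl-capped diene.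
3. Forward order: the chain is grown linearly from a pool lactone; the oxolane ring is closed first (5-exo-dig onto C9≡C10), the dienyl unit is then attached at C2, and the macrocycle is closed in step 19, followed by three functional-group steps.
4. Stereochemistry: C6 from the lactone; C8 by trans-selective lactone enolate methylation; C3/C4 by Sharpless epoxidation with L-(+)-tartrate; the Z-enol ether by anti-oxyauration; C12 in the ring closure (substrate control: chelated Z-alkylidene oxolane, tether on the face opposite the C8 methyl).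
5. Helpers: C2 is kept at the alcohol level as a silyl ether during the nickel step and oxidised last; the C12 oxygen is carried as a silyl ether until the oxolane is in place.

Key step: step 19

Remark: cembrane numbering is used for locants (C1 isopropylidene carbon with C15, C2 ketone, C3/C4 epoxide, C6–O–C9 oxolane, C8 ring methyl, C10 enol-ether CH, C12 acetoxy carbon, C13/C14 the adjoining ring CH2 groups).
Remark: lactone 1 (D-glutamic acid series) is taken as commercially available; C2 is carried as a mixture of carbinol epimers in 24–28 (SMILES without a descriptor at C2) and is erased in step 22, as is the propylene-oxide carbinol in step 14.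

**Route**

Step 1
Reactants: 1 (5R)-5-(hydroxymethyl)oxolan-2-one
Product: 2 (5R)-5-{[tert-butyl(diphenyl)silyl]oxymethyl}oxolan-2-one
Conditions: tBuPh2SiCl, imidazole, DMF, 0 °C to rt
Reagents that add atoms: tert-butyl(chloro)diphenylsilane, CC(C)(C)[Si](Cl)(c1ccccc1)c1ccccc1
Why: Imidazole-promoted silylation of the primary alcohol installs the bulky group that will direct the next alkylation.

Step 2
Reactants: 2 (5R)-5-{[tert-butyl(diphenyl)silyl]oxymethyl}oxolan-2-one
Product: 4 (3S,5R)-5-{[tert-butyl(diphenyl)silyl]oxymethyl}-3-methyloxolan-2-one, via lithium lactone enolate 3 (not isolated)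
Conditions: LiN(SiMe3)2, THF, −78 °C; then MeI, −78 °C
Reagents that add atoms: iodomethane, C[I]
Why: Kinetic alkylation of the γ-butyrolactone enolate should occur anti to the bulky silyloxymethyl group, setting C8 (3S) trans to C6 by substrate control.

Step 3
Reactants: 4 (3S,5R)-5-{[tert-butyl(diphenyl)silyl]oxymethyl}-3-methyloxolan-2-one
Product: 5 (3S,5R)-5-{[tert-butyl(diphenyl)silyl]oxymethyl}-3-methyloxolan-2-ol (anomers)
Conditions: iBu2AlH, CH2Cl2, −78 °C; Rochelle salt work-up
Reagents that add atoms: none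
Why: Low-temperature half-reduction of a γ-lactone stops at the lactol because the tetrahedral aluminate is stable until work-up.

Step 4
Reactants: 5 (3S,5R)-5-{[tert-butyl(diphenyl)silyl]oxymethyl}-3-methyloxolan-2-ol
Product: 6 (2R,4S)-1-{[tert-butyl(diphenyl)silyl]oxy}-4-methylhex-5-yn-2-ol
Conditions: Ohira–Bestmann reagent, K2CO3, MeOH, 0 °C to rt
Reagents that add atoms: dimethyl (1-diazo-2-oxopropyl)phosphonate, CC(=O)C(=[N+]=[N-])P(=O)(OC)OC
Why: Seyferth–Gilbert homologation of the open hydroxy-aldehyde form of the lactol gives the terminal alkyne (C9≡C10) under conditions mild enough to preserve the α-stereocentre C8.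

Step 5
Reactants: 6 (2R,4S)-1-{[tert-butyl(diphenyl)silyl]oxy}-4-methylhex-5-yn-2-ol
Product: 8 (2S,6S,8R)-9-{[tert-butyl(diphenyl)silyl]oxy}-6-methylnon-4-yne-2,8-diol, via dilithio alkoxide acetylide 7 (not isolated)
Conditions: nBuLi (2.1 equiv), THF, −78 °C; then BF3·OEt2, (S)-propylene oxide, −78 °C
Reagents that add atoms: (S)-2-methyloxirane, C[C@H]1CO1
Why: The BF3-activated epoxide is opened at its CH2 by the lithium acetylide (Yamaguchi-type alkynylation) while the C6 alkoxide stays inert as its boron complex; the new carbinol is later oxidised.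

Step 6
Reactants: 8 (2S,6S,8R)-9-{[tert-butyl(diphenyl)silyl]oxy}-6-methylnon-4-yne-2,8-diol
Product: 9 (2R,4S,8S)-4-methylnon-5-yne-1,2,8-triol
Conditions: Bu4NF, THF, rt
Reagents that add atoms: none
Why: Fluoride cleaves the Si–O bond of the primary silyl ether and leaves the alkyne untouched.

Step 7
Reactants: 9 (2R,4S,8S)-4-methylnon-5-yne-1,2,8-triol
Product: 11 (2S,6S)-6-methyl-7-[(2R)-oxiran-2-yl]hept-4-yn-2-ol, via primary tosylate 10 (not isolated)
Conditions: TsCl, Bu2SnO (cat.), Et3N, CH2Cl2, 0 °C; then K2CO3, MeOH, rt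
Reagents that add atoms: none
Why: Tin-catalysed sulfonylation is selective for the primary hydroxyl of the 1,2-diol (stannylene acetal), and the neighbouring C6 alkoxide then closes the epoxide by intramolecular SN2 with retention at C6.

Step 8
Reactants: 11 (2S,6S)-6-methyl-7-[(2R)-oxiran-2-yl]hept-4-yn-2-ol
Product: 12 tert-butyl(dimethyl){[(2S,6S)-6-methyl-7-[(2R)-oxiran-2-yl]hept-4-yn-2-yl]oxy}silane
Conditions: tBuMe2SiCl, imidazole, DMF, rt
Reagents that add atoms: tert-butyl(chloro)dimethylsilane, CC(C)(C)[Si](C)(C)Cl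
Why: Silylation masks the remaining secondary hydroxyl (later C12–O) so that only the C6 hydroxyl can add to the alkyne in step 12.

Step 9
Reactants: 12 tert-butyl(dimethyl){[(2S,6S)-6-methyl-7-[(2R)-oxiran-2-yl]hept-4-yn-2-yl]oxy}silane
Product: 13 (4R,6S,10S)-10-{[tert-butyl(dimethyl)silyl]oxy}-6-methylundeca-1,7-diyn-4-ol
Conditions: HC≡CLi·H2NCH2CH2NH2, DMSO, rt
Reagents that add atoms: lithium acetylide ethylenediamine complex, [Li]C#C.NCCN
Why: The acetylide opens the terminal epoxide at the less hindered carbon (SN2), forming C4–C5 and releasing the C6 hydroxyl with unchanged configuration.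

Step 10
Reactants: 13 (4R,6S,10S)-10-{[tert-butyl(dimethyl)silyl]oxy}-6-methylundeca-1,7-diyn-4-ol
Product: 15 (2E,5R,7S,11S)-11-{[tert-butyl(dimethyl)silyl]oxy}-3,7-dimethyldodec-2-en-8-yne-1,5-diol, via alkenylalane 14 (not isolated)
Conditions: Me3Al, Cp2ZrCl2 (cat.), CH2Cl2, 0 °C to rt; then (CH2O)n, THF, 0 °C to rt
Reagents that add atoms: trimethylaluminium, C[Al](C)C; paraformaldehyde (as formaldehyde), C=O
Why: Zirconium-catalysed syn-carboalumination (Negishi) of the terminal alkyne puts methyl on C4 and aluminium on C3, and hydroxymethylation with retention fixes the E-trisubstituted allylic alcohol, the internal dialkyl alkyne reacting much more slowly.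

Step 11
Reactants: 15 (2E,5R,7S,11S)-11-{[tert-butyl(dimethyl)silyl]oxy}-3,7-dimethyldodec-2-en-8-yne-1,5-diol
Product: 16 (2R,4S,8S)-8-{[tert-butyl(dimethyl)silyl]oxy}-1-[(2S,3S)-3-(hydroxymethyl)-2-methyloxiran-2-yl]-4-methylnon-5-yn-2-ol
Conditions: Ti(OiPr)4 (cat.), L-(+)-diethyl tartrate (cat.), tBuOOH, 4 Å sieves, CH2Cl2, −20 °C
Reagents that add atoms: tert-butyl hydroperoxide, CC(C)(C)OO
Why: Sharpless asymmetric epoxidation of the primary E-allylic alcohol under reagent control with L-(+)-tartrate should give the (2S,3S)-epoxy alcohol, which carries the target configuration at C3 and C4.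

Step 12
Reactants: 16 (2R,4S,8S)-8-{[tert-butyl(dimethyl)silyl]oxy}-1-[(2S,3S)-3-(hydroxymethyl)-2-methyloxiran-2-yl]-4-methylnon-5-yn-2-ol
Product: 17 {(2S,3S)-3-[((2R,4S,5Z)-5-{(3S)-3-[tert-butyl(dimethyl)silyl]oxybutylidene}-4-methyloxolan-2-yl)methyl]-3-methyloxiran-2-yl}methanol
Conditions: AuCl (5 mol%), K2CO3 (10 mol%), MeCN, rt
Reagents that add atoms: none
Why: Gold-catalysed 5-exo-dig hydroalkoxylation of the 4-alkyn-1-ol (anti-oxyauration of C9≡C10 by the C6 hydroxyl, then protodeauration with retention) should give the oxolane with the Z-enol ether, C11 cis to oxygen.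

Step 13
Reactants: 17 {(2S,3S)-3-[((2R,4S,5Z)-5-{(3S)-3-[tert-butyl(dimethyl)silyl]oxybutylidene}-4-methyloxolan-2-yl)methyl]-3-methyloxiran-2-yl}methanol
Product: 18 (2S,4Z)-4-[(3S,5R)-5-{[(2S,3S)-3-(hydroxymethyl)-2-methyloxiran-2-yl]methyl}-3-methyloxolan-2-ylidene]butan-2-ol
Conditions: Bu4NF, THF, 0 °C to rt; crude product kept basic and used directly
Reagents that add atoms: none
Why: Fluoride removes the secondary silyl ether under basic conditions, which spare the enol ether and avoid acid-induced spiroketalisation of the resulting γ-hydroxy enol ether.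

Step 14
Reactants: 18 (2S,4Z)-4-[(3S,5R)-5-{[(2S,3S)-3-(hydroxymethyl)-2-methyloxiran-2-yl]methyl}-3-methyloxolan-2-ylidene]butan-2-ol
Product: 19 (2R,3S)-3-methyl-3-{[(2R,4S,5Z)-4-methyl-5-(3-oxobutylidene)oxolan-2-yl]methyl}oxirane-2-carbaldehyde
Conditions: SO3·pyridine, DMSO, iPr2NEt, CH2Cl2, 0 °C
Reagents that add atoms: none
Why: Parikh–Doering oxidation converts the primary epoxy alcohol into the aldehyde and the secondary alcohol into the methyl ketone in a medium that stays basic throughout.

Step 15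
Reactants: 20 1,1-dibromo-2-methylprop-1-ene
Product: 21 3-bromo-4-methylpenta-1,3-diene
Conditions: vinylboronic acid pinacol ester (1.0 equiv), Pd(PPh3)4 (cat.), K2CO3, THF/H2O, 60 °C
Reagents that add atoms: 4,4,5,5-tetramethyl-2-vinyl-1,3,2-dioxaborolane, C=CB1OC(C)(C)C(C)(C)O1
Why: Suzuki–Miyaura mono-coupling of the gem-dibromoalkene stops after one vinylation because the remaining bromide sits on a more hindered, fully substituted alkene carbon.

Step 16
Reactants: 21 3-bromo-4-methylpenta-1,3-diene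
Product: 23 3-iodo-4-methylpenta-1,3-diene, via dienyllithium 22 (not isolated)
Conditions: tBuLi (2 equiv), Et2O, −78 °C; then I2, −78 °C to rt
Reagents that add atoms: iodine, [I][I]
Why: Bromine–lithium exchange followed by iodinolysis gives the alkenyl iodide, which undergoes oxidative addition to nickel much faster than the bromide in the next step.

Step 17
Reactants: 19 (2R,3S)-3-methyl-3-{[(2R,4S,5Z)-4-methyl-5-(3-oxobutylidene)oxolan-2-yl]methyl}oxirane-2-carbaldehyde; 23 3-iodo-4-methylpenta-1,3-diene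
Product: 24 (4Z)-4-[(3S,5R)-5-({(2S,3S)-3-[2-ethenyl-1-hydroxy-3-methylbut-2-en-1-yl]-2-methyloxiran-2-yl}methyl)-3-methyloxolan-2-ylidene]butan-2-one (C2 carbinol epimers)
Conditions: CrCl2 (excess), NiCl2 (cat.), DMSO, rt
Reagents that add atoms: none
Why: In the Nozaki–Hiyama–Kishi coupling the alkenylchromium species adds to the aldehyde and not to the enolisable methyl ketone, forming C1–C2; the new C2 centre is uncontrolled and is erased in step 22.

Step 18
Reactants: 24 (4Z)-4-[(3S,5R)-5-({(2S,3S)-3-[2-ethenyl-1-hydroxy-3-methylbut-2-en-1-yl]-2-methyloxiran-2-yl}methyl)-3-methyloxolan-2-ylidene]butan-2-one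
Product: 25 (4Z)-4-[(3S,5R)-5-({(2S,3S)-3-[2-ethenyl-3-methyl-1-(triethylsilyloxy)but-2-en-1-yl]-2-methyloxiran-2-yl}methyl)-3-methyloxolan-2-ylidene]butan-2-one
Conditions: Et3SiCl, imidazole, DMF, rt
Reagents that add atoms: chlorotriethylsilane, CC[Si](Cl)(CC)CC
Why: Silylation keeps C2 at the alcohol level, so that the nickel step meets an electron-rich diene and an unactivated epoxide and no enone, epoxy ketone or allylic alkoxide.

Step 19
Reactants: 25 (4Z)-4-[(3S,5R)-5-({(2S,3S)-3-[2-ethenyl-3-methyl-1-(triethylsilyloxy)but-2-en-1-yl]-2-methyloxiran-2-yl}methyl)-3-methyloxolan-2-ylidene]butan-2-one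
Product: 26 (3S,4S,6R,8S,9Z,12R)-3,4:6,9-diepoxy-2-(triethylsilyloxy)cembra-1(15),9-dien-12-ol
Conditions: Ni(acac)2 (20 mol%), Et2Zn (3 equiv), THF, rt, syringe-pump addition to high dilution; pH 7 buffer quench
Reagents that add atoms: none
Why: Proposed new method: Et2Zn reduces Ni(acac)2 to zerovalent nickel, which binds the 1,3-diene (C13=C14–C1=C15) and the zinc-activated C12 ketone and undergoes oxidative cyclisation to an oxanickelacycle in which the C12–C13 bond is made and nickel is held as an allyl over C14–C1–C15; ethyl transfer from zinc, β-hydride elimination (ethene) and C–H reductive elimination at the proximal, secondary allyl terminus C14 then release the zinc alkoxide of the bishomoallylic tertiary alcohol with the tetrasubstituted C1=C15 alkene intact. The closest known reaction type is the Ni(acac)2/Et2Zn-promoted homoallylation of aldehydes and ketones with 1,3-dienes, established between two molecules and for five- and six-membered ring closures, but not for a macrocyclisation nor for a 2-substituted 4,4-dimethyl diene. The step closes the 14-membered carbocycle (and thereby the 13-membered ring through the oxolane oxygen) by C12–C13 bond formation, exo with respect to the C12 carbonyl and endo with respect to the C13=C14 vinyl group. C12 is the only new stereocentre and is substrate-controlled: the Z-alkylidene oxolane keeps C11 and the ring oxygen cis, so a zinc centre can bridge that oxygen and the carbonyl oxygen, and the tether, which leaves C6 on the oxolane face opposite the C8 methyl, should bring C13 to the Re face of the chelated ketone, which corresponds to 12R. The step needs C13 rather than C15 to bond (C15 is fully substituted), hydrogen delivery to C14 rather than C15 (secondary versus tertiary allyl terminus), reaction of the vinyl-capped diene in preference to the enol ether and the epoxide (neither binds zerovalent nickel well, and C2 is kept as its silyl ether), and ring closure in preference to oligomerisation (slow addition at high dilution).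

Step 20
Reactants: 26 (3S,4S,6R,8S,9Z,12R)-3,4:6,9-diepoxy-2-(triethylsilyloxy)cembra-1(15),9-dien-12-ol
Product: 27 (3S,4S,6R,8S,9Z,12R)-3,4:6,9-diepoxy-2-(triethylsilyloxy)cembra-1(15),9-dien-12-yl acetate
Conditions: Ac2O, DMAP, Et3N, CH2Cl2, rt to 35 °C, on the crude carbinol
Reagents that add atoms: acetic anhydride, CC(=O)OC(C)=O
Why: DMAP-catalysed acylation (N-acetylpyridinium) esterifies the tertiary alcohol under basic conditions before this γ-hydroxy enol ether can spiroketalise.

Step 21
Reactants: 27 (3S,4S,6R,8S,9Z,12R)-3,4:6,9-diepoxy-2-(triethylsilyloxy)cembra-1(15),9-dien-12-yl acetate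
Product: 28 (3S,4S,6R,8S,9Z,12R)-3,4:6,9-diepoxy-2-hydroxycembra-1(15),9-dien-12-yl acetate (C2 epimers)
Conditions: Bu4NF, AcOH, THF, 0 °C to rt
Reagents that add atoms: none
Why: Buffered fluoride cleaves the triethylsilyl ether, the acetic acid preventing alkoxide-induced epoxide migration and loss of the tertiary acetate.

Step 22
Reactants: 28 (3S,4S,6R,8S,9Z,12R)-3,4:6,9-diepoxy-2-hydroxycembra-1(15),9-dien-12-yl acetate
Product: 29 (3R,4S,6R,8S,9Z,12R)-3,4:6,9-diepoxy-2-oxocembra-1(15),9-dien-12-yl acetate (CNP0162736.1)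
Conditions: Dess–Martin periodinane, NaHCO3, CH2Cl2, 0 °C to rt
Reagents that add atoms: none
Why: Buffered Dess–Martin oxidation of the secondary allylic alcohol gives the C2 ketone, converging both C2 epimers on the target without touching the epoxide, enol ether or acetate.

**Compound list**

1 | (5R)-5-(hydroxymethyl)oxolan-2-one | O=C1CC[C@H](CO)O1 | starting material
2 | (5R)-5-{[tert-butyl(diphenyl)silyl]oxymethyl}oxolan-2-one | O=C1CC[C@H](CO[Si](c2ccccc2)(c2ccccc2)C(C)(C)C)O1 | intermediate
3 | lithium enolate of lactone 2 | [Li]OC1=CC[C@H](CO[Si](c2ccccc2)(c2ccccc2)C(C)(C)C)O1 | intermediate (not isolated)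
4 | (3S,5R)-5-{[tert-butyl(diphenyl)silyl]oxymethyl}-3-methyloxolan-2-one (3,5-trans) | O=C1[C@@H](C)C[C@H](CO[Si](c2ccccc2)(c2ccccc2)C(C)(C)C)O1 | intermediate
5 | (3S,5R)-5-{[tert-butyl(diphenyl)silyl]oxymethyl}-3-methyloxolan-2-ol (anomers) | OC1[C@@H](C)C[C@H](CO[Si](c2ccccc2)(c2ccccc2)C(C)(C)C)O1 | intermediate
6 | (2R,4S)-1-{[tert-butyl(diphenyl)silyl]oxy}-4-methylhex-5-yn-2-ol | C#C[C@@H](C)C[C@@H](O)CO[Si](c1ccccc1)(c1ccccc1)C(C)(C)C | intermediate
7 | dilithio derivative of 6 (lithium alkoxide, lithium acetylide) | [Li]C#C[C@@H](C)C[C@@H](O[Li])CO[Si](c1ccccc1)(c1ccccc1)C(C)(C)C | intermediate (not isolated)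
8 | (2S,6S,8R)-9-{[tert-butyl(diphenyl)silyl]oxy}-6-methylnon-4-yne-2,8-diol | C[C@H](O)CC#C[C@@H](C)C[C@@H](O)CO[Si](c1ccccc1)(c1ccccc1)C(C)(C)C | intermediate
9 | (2R,4S,8S)-4-methylnon-5-yne-1,2,8-triol | C[C@H](O)CC#C[C@@H](C)C[C@@H](O)CO | intermediate
10 | (2R,4S,8S)-2,8-dihydroxy-4-methylnon-5-yn-1-yl 4-methylbenzenesulfonate | C[C@H](O)CC#C[C@@H](C)C[C@@H](O)COS(=O)(=O)c1ccc(C)cc1 | intermediate (not isolated)
11 | (2S,6S)-6-methyl-7-[(2R)-oxiran-2-yl]hept-4-yn-2-ol | C[C@H](O)CC#C[C@@H](C)C[C@@H]1CO1 | intermediate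
12 | tert-butyl(dimethyl){[(2S,6S)-6-methyl-7-[(2R)-oxiran-2-yl]hept-4-yn-2-yl]oxy}silane | C[C@H](O[Si](C)(C)C(C)(C)C)CC#C[C@@H](C)C[C@@H]1CO1 | intermediate
13 | (4R,6S,10S)-10-{[tert-butyl(dimethyl)silyl]oxy}-6-methylundeca-1,7-diyn-4-ol | C[C@H](O[Si](C)(C)C(C)(C)C)CC#C[C@@H](C)C[C@@H](O)CC#C | intermediate
14 | (E)-alkenyl(dimethyl)alane from 13, C6 oxygen as dimethylaluminium alkoxide | C[C@H](O[Si](C)(C)C(C)(C)C)CC#C[C@@H](C)C[C@@H](O[Al](C)C)C/C(C)=C/[Al](C)C | intermediate (not isolated)
15 | (2E,5R,7S,11S)-11-{[tert-butyl(dimethyl)silyl]oxy}-3,7-dimethyldodec-2-en-8-yne-1,5-diol | C[C@H](O[Si](C)(C)C(C)(C)C)CC#C[C@@H](C)C[C@@H](O)C/C(C)=C/CO | intermediate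
16 | (2R,4S,8S)-8-{[tert-butyl(dimethyl)silyl]oxy}-1-[(2S,3S)-3-(hydroxymethyl)-2-methyloxiran-2-yl]-4-methylnon-5-yn-2-ol | C[C@H](O[Si](C)(C)C(C)(C)C)CC#C[C@@H](C)C[C@@H](O)C[C@]1(C)O[C@H]1CO | intermediate
17 | {(2S,3S)-3-[((2R,4S,5Z)-5-{(3S)-3-[tert-butyl(dimethyl)silyl]oxybutylidene}-4-methyloxolan-2-yl)methyl]-3-methyloxiran-2-yl}methanol | C[C@H](O[Si](C)(C)C(C)(C)C)C/C=C1\O[C@H](C[C@@H]1C)C[C@]1(C)O[C@H]1CO | intermediate
18 | (2S,4Z)-4-[(3S,5R)-5-{[(2S,3S)-3-(hydroxymethyl)-2-methyloxiran-2-yl]methyl}-3-methyloxolan-2-ylidene]butan-2-ol | C[C@H](O)C/C=C1\O[C@H](C[C@@H]1C)C[C@]1(C)O[C@H]1CO | intermediate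
19 | (2R,3S)-3-methyl-3-{[(2R,4S,5Z)-4-methyl-5-(3-oxobutylidene)oxolan-2-yl]methyl}oxirane-2-carbaldehyde | CC(=O)C/C=C1\O[C@H](C[C@@H]1C)C[C@]1(C)O[C@H]1C=O | intermediate
20 | 1,1-dibromo-2-methylprop-1-ene | CC(C)=C(Br)Br | starting material
21 | 3-bromo-4-methylpenta-1,3-diene | C=CC(Br)=C(C)C | intermediate
22 | (4-methylpenta-1,3-dien-3-yl)lithium | [Li]C(C=C)=C(C)C | intermediate (not isolated)
23 | 3-iodo-4-methylpenta-1,3-diene | [I]C(C=C)=C(C)C | intermediate
24 | (4Z)-4-[(3S,5R)-5-({(2S,3S)-3-[2-ethenyl-1-hydroxy-3-methylbut-2-en-1-yl]-2-methyloxiran-2-yl}methyl)-3-methyloxolan-2-ylidene]butan-2-one (C2 carbinol epimers) | CC(=O)C/C=C1\O[C@H](C[C@@H]1C)C[C@]1(C)O[C@H]1C(O)C(C=C)=C(C)C | intermediate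
25 | (4Z)-4-[(3S,5R)-5-({(2S,3S)-3-[2-ethenyl-3-methyl-1-(triethylsilyloxy)but-2-en-1-yl]-2-methyloxiran-2-yl}methyl)-3-methyloxolan-2-ylidene]butan-2-one (C2 epimers) | CC(=O)C/C=C1\O[C@H](C[C@@H]1C)C[C@]1(C)O[C@H]1C(O[Si](CC)(CC)CC)C(C=C)=C(C)C | intermediate
26 | (3S,4S,6R,8S,9Z,12R)-3,4:6,9-diepoxy-2-(triethylsilyloxy)cembra-1(15),9-dien-12-ol (C2 epimers) | O[C@@]1(C)C/C=C2\O[C@H](C[C@@H]2C)C[C@]2(C)O[C@H]2C(O[Si](CC)(CC)CC)C(=C(C)C)CC1 | intermediate
27 | (3S,4S,6R,8S,9Z,12R)-3,4:6,9-diepoxy-2-(triethylsilyloxy)cembra-1(15),9-dien-12-yl acetate (C2 epimers) | CC(=O)O[C@@]1(C)C/C=C2\O[C@H](C[C@@H]2C)C[C@]2(C)O[C@H]2C(O[Si](CC)(CC)CC)C(=C(C)C)CC1 | intermediate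
28 | (3S,4S,6R,8S,9Z,12R)-3,4:6,9-diepoxy-2-hydroxycembra-1(15),9-dien-12-yl acetate (C2 epimers) | CC(=O)O[C@@]1(C)C/C=C2\O[C@H](C[C@@H]2C)C[C@]2(C)O[C@H]2C(O)C(=C(C)C)CC1 | intermediate
29 | (3R,4S,6R,8S,9Z,12R)-3,4:6,9-diepoxy-2-oxocembra-1(15),9-dien-12-yl acetate (CNP0162736.1) | CC(=O)O[C@@]1(C)C/C=C2\O[C@H](C[C@@H]2C)C[C@]2(C)O[C@H]2C(=O)C(=C(C)C)CC1 | target

**Step count and risks**

Total steps: 22. Longest linear sequence: 20 (steps 1–14 and 17–22); steps 15–16 form the diene branch.

Risk 1 – step 19. Oligomerisation, ethyl transfer or simple carbonyl reduction may outrun the oxidative cyclisation; a nickel hydride may move the enol-ether double bond; and attack on the wrong face of the C12 carbonyl would give the 12-epimer if the zinc chelate does not dominate. The fallback is a two-stage, known ring closure that sets out from 25 and returns at 26. Hydroboration of the vinyl group with 9-BBN (THF, then NaBO3) should give the C13 primary alcohol F1. PPh3, I2 and imidazole convert it into the C13 iodide F2. SmI2 with catalytic NiI2 in THF at high dilution then effects the intramolecular Barbier addition of the alkylsamarium to the methyl ketone, giving 26.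

Risk 2 – step 12. Closure in the 6-endo sense, acid-induced migration of the exocyclic double bond into the ring, or addition of a second hydroxyl to the enol ether may compete, and the Z geometry may be eroded. The fallback sets out from 16 and returns at 17. Iodoetherification (I2, NaHCO3, MeCN, 0 °C) closes the oxolane by anti addition to give the E-configured iodo enol ether F3. Pd(PPh3)4-catalysed reduction with Bu3SnH then replaces iodine by hydrogen with retention of the double-bond geometry, giving 17.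

Risk 3 – step 17. Oxidative addition of the hindered iodide may be slow, and divalent chromium may open the epoxy aldehyde reductively or the aldehyde may decompose during a long reaction. The fallback sets out from 21 and 19 and returns at 24. Lithiation of 21 (tBuLi, Et2O, −78 °C) gives 22, and transmetallation with ClTi(OiPr)3 gives the dienyltitanium triisopropoxide F4. This non-basic reagent should add to the aldehyde of 19 at −78 to −30 °C and leave the enolisable methyl ketone untouched.

Further compounds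
F1 | step 19 | (4Z)-4-[(3S,5R)-5-({(2S,3S)-3-[2-(2-hydroxyethyl)-3-methyl-1-(triethylsilyloxy)but-2-en-1-yl]-2-methyloxiran-2-yl}methyl)-3-methyloxolan-2-ylidene]butan-2-one | CC(=O)C/C=C1\O[C@H](C[C@@H]1C)C[C@]1(C)O[C@H]1C(O[Si](CC)(CC)CC)C(CCO)=C(C)C
F2 | step 19 | (4Z)-4-[(3S,5R)-5-({(2S,3S)-3-[2-(2-iodoethyl)-3-methyl-1-(triethylsilyloxy)but-2-en-1-yl]-2-methyloxiran-2-yl}methyl)-3-methyloxolan-2-ylidene]butan-2-one | CC(=O)C/C=C1\O[C@H](C[C@@H]1C)C[C@]1(C)O[C@H]1C(O[Si](CC)(CC)CC)C(CC[I])=C(C)C
F3 | step 12 | {(2S,3S)-3-[((2R,4S,5E)-5-{(3S)-3-[tert-butyl(dimethyl)silyl]oxy-1-iodobutylidene}-4-methyloxolan-2-yl)methyl]-3-methyloxiran-2-yl}methanol | C[C@H](O[Si](C)(C)C(C)(C)C)C/C([I])=C1\O[C@H](C[C@@H]1C)C[C@]1(C)O[C@H]1CO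
F4 | step 17 | (4-methylpenta-1,3-dien-3-yl)tris(propan-2-olato)titanium | C=CC(=C(C)C)[Ti](OC(C)C)(OC(C)C)OC(C)C
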